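**Retrosynthetic overview**

1. Monotesone A (11) comes from (2S)-flavanone triacetate 10 by deacetylation, and 10 from 2,4-cis-flavan-4-ol 9 by oxidation of the C4 carbinol, whose oxygen is the ketone oxygen.
2. Ring C (O1–C2–C3–C4–C4a–C8a) is the only ring formed. It is cut at C3–C4 and O1–C2 into salicylaldehyde 2 (O1, C8a, C4a, C4 with ring A) and styrene 8 (C2, C3 with ring B); rings A and B are bought.
3. The feature used: C2 carries the electron-rich ring B (para-prenyloxy), which stabilises positive charge at C2, and C4 carries oxygen. The formyl carbon of an ortho-hydroxybenzaldehyde and the CH2 of a styrene therefore have matched polarity for a cationic hetero-[4+2].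
4. All three phenol oxygens travel as acetates. An electron-poor ring A makes the aldehyde more electrophilic and keeps the C4 carbinol of 9 from ionising under the acid, so the catalyst-set C4 can pass its configuration to C2 before C4 is erased.
5. Aldehyde 2 comes in one step from 2,4,6-trihydroxybenzaldehyde; styrene 8 comes from 3,4-dihydroxybenzaldehyde by 4-O-prenylation, Wittig methylenation and acetylation.

Key step: step 5

Assumption: the sense of induction of the confined acid cannot be predicted with certainty. The catalyst enantiomer that gives (2S,4S)-9 is chosen by trial, once the first experiment shows which face of the aldehyde is attacked. Prenyl means 3-methylbut-2-enyl.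

**Route**

Step 1
Reactants: 1 2,4,6-trihydroxybenzaldehyde
Product: 2 2,4-diacetoxy-6-hydroxybenzaldehyde
Conditions: Ac2O (2.05 equiv), pyridine (2.5 equiv), EtOAc, 0 °C
Reagents that add atoms: acetic anhydride CC(=O)OC(C)=O
Why: Selective O-acetylation; the para hydroxyl and one ortho hydroxyl are acylated, while the remaining ortho hydroxyl is hydrogen-bonded to the formyl oxygen and is the least nucleophilic, so two equivalents of anhydride should stop at the diacetate.

Step 2
Reactants: 3 3,4-dihydroxybenzaldehyde; 4 1-bromo-3-methylbut-2-ene (prenyl bromide)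
Product: 5 3-hydroxy-4-(3-methylbut-2-enyloxy)benzaldehyde
Conditions: NaHCO3 (1.5 equiv), DMF, 40 °C
Reagents that add atoms: none
Why: Williamson etherification; with a weak base only the more acidic 4-OH (para to the formyl group) is deprotonated to a useful extent, so mono-alkylation should be selective for O4.

Step 3
Reactants: 5 3-hydroxy-4-(3-methylbut-2-enyloxy)benzaldehyde
Product: 7 2-(3-methylbut-2-enyloxy)-5-vinylphenol, via potassium 5-formyl-2-(3-methylbut-2-enyloxy)phenolate 6 (not isolated)
Conditions: Ph3PCH3Br (2.5 equiv), KOtBu (2.4 equiv), THF, 0 °C → rt; aq NH4Cl quench; BHT (trace) on concentration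
Reagents that add atoms: methyltriphenylphosphonium bromide C[P+](c1ccccc1)(c1ccccc1)c1ccccc1.[Br-]
Why: Wittig methylenation; the first equivalent of base turns the phenol into phenolate 6, which does not interfere, and the excess ylide converts the formyl group into the vinyl group without touching the prenyl ether.

Step 4
Reactants: 7 2-(3-methylbut-2-enyloxy)-5-vinylphenol
Product: 8 2-(3-methylbut-2-enyloxy)-5-vinylphenyl acetate
Conditions: Ac2O (1.3 equiv), Et3N (1.5 equiv), DMAP (5 mol%), CH2Cl2, 0 °C
Reagents that add atoms: acetic anhydride CC(=O)OC(C)=O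
Why: DMAP-catalysed acetylation of the phenol; it masks the nucleophilic phenol and tempers ring B for the acid step.

Step 5
Reactants: 2 2,4-diacetoxy-6-hydroxybenzaldehyde; 8 2-(3-methylbut-2-enyloxy)-5-vinylphenyl acetate
Product: 9 (2S,4S)-5,7-diacetoxy-2-[3-acetoxy-4-(3-methylbut-2-enyloxy)phenyl]chroman-4-ol
Conditions: imidodiphosphorimidate Brønsted acid of the required handedness (IDPi; two 3,3'-bis[3,5-bis(trifluoromethyl)phenyl]-BINOL units, N-Tf; 5 mol%), 5 Å MS, CHCl3, −40 °C; 8 added slowly to 2 (1.3 equiv)
Reagents that add atoms: none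
Why: Proposed new method: the confined acid hydrogen-bonds to (in the limit protonates) the formyl oxygen of 2 while the neighbouring phenol OH gives a second contact in the chiral pocket; the CH2 terminus of 8 adds to the Si face of this hydroxycarbenium ion (the O-protonated ortho-quinone methide tautomer of 2), forming C3–C4 and setting C4 as S, and the resulting C2 benzylic cation, stabilised by the para-prenyloxy group and paired with the chiral anion, is captured by the phenol oxygen to form O1–C2. The closest known reactions are the racemic acid-mediated [4+2] of salicylaldehyde-derived oxocarbenium ions with styrenes to 2,4-cis-4-alkoxyflavans and the asymmetric Prins cyclisations and ortho-quinone methide cycloadditions of salicylaldehydes under confined imidodiphosphate-type acids; an intermolecular enantioselective version with a free aldehyde and a simple styrene has not been described. Ring C closes as a six-membered oxa-cyclisation of a phenol onto a benzylic cation (formally an asynchronous inverse-demand hetero-[4+2]) through a half-chair with the C2 aryl group and the C4 hydroxyl both pseudo-equatorial. C4 is set by the catalyst (enantiofacial attack on the aldehyde) and C2 by the substrate relative to C4: the cis closure should be kinetically preferred and is also the thermodynamic outcome if O1–C2 re-ionises, so 4S is translated into 2S. The step needs chemoselectivity for the styrene over the prenyl olefin, secured by the much higher nucleophilicity of the para-alkoxystyrene terminus, which alone places the cation next to ring B and so also fixes the regiochemistry; it also needs a C4 carbinol that does not ionise, secured by the acetyl groups that make ring A electron-poor and leave the phenol OH as the only internal nucleophile.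

Step 6
Reactants: 9 (2S,4S)-5,7-diacetoxy-2-[3-acetoxy-4-(3-methylbut-2-enyloxy)phenyl]chroman-4-ol
Product: 10 (2S)-5,7-diacetoxy-2-[3-acetoxy-4-(3-methylbut-2-enyloxy)phenyl]chroman-4-one
Conditions: Dess–Martin periodinane (1.3 equiv), CH2Cl2, 0 °C → rt
Reagents that add atoms: none
Why: Dess–Martin oxidation of the benzylic secondary alcohol under non-basic conditions that leave the prenyl olefin, the aryl acetates and C2 untouched and erase C4 as planned; 9 is taken on at once and kept away from amine bases so that the 5-acetyl group cannot shift to O4.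

Step 7
Reactants: 10 (2S)-5,7-diacetoxy-2-[3-acetoxy-4-(3-methylbut-2-enyloxy)phenyl]chroman-4-one
Product: 11 monotesone A, (2S)-5,7-dihydroxy-2-[3-hydroxy-4-(3-methylbut-2-enyloxy)phenyl]chroman-4-one
Conditions: NH4OAc (10 equiv), MeOH/H2O 4:1, rt
Reagents that add atoms: none
Why: Ammonium acetate-mediated methanolysis of aryl acetates at neutral pH; no strong base is present, so the enolate/retro-oxa-Michael (chalcone) pathway that would racemise C2 should stay closed, and the prenyl ether is inert.

**Compound list**

1 | 2,4,6-trihydroxybenzaldehyde | O=Cc1c(O)cc(O)cc1O | starting material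
2 | 2,4-diacetoxy-6-hydroxybenzaldehyde | O=Cc1c(O)cc(OC(C)=O)cc1OC(C)=O | intermediate
3 | 3,4-dihydroxybenzaldehyde | O=Cc1ccc(O)c(O)c1 | starting material
4 | 1-bromo-3-methylbut-2-ene (prenyl bromide) | CC(C)=CCBr | starting material
5 | 3-hydroxy-4-(3-methylbut-2-enyloxy)benzaldehyde | O=Cc1ccc(OCC=C(C)C)c(O)c1 | intermediate
6 | potassium 5-formyl-2-(3-methylbut-2-enyloxy)phenolate | O=Cc1ccc(OCC=C(C)C)c([O-])c1.[K+] | intermediate
7 | 2-(3-methylbut-2-enyloxy)-5-vinylphenol | C=Cc1ccc(OCC=C(C)C)c(O)c1 | intermediate
8 | 2-(3-methylbut-2-enyloxy)-5-vinylphenyl acetate | C=Cc1ccc(OCC=C(C)C)c(OC(C)=O)c1 | intermediate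
9 | (2S,4S)-5,7-diacetoxy-2-[3-acetoxy-4-(3-methylbut-2-enyloxy)phenyl]chroman-4-ol (2,4-cis) | CC(C)=CCOc1ccc([C@@H]2C[C@H](O)c3c(OC(C)=O)cc(OC(C)=O)cc3O2)cc1OC(C)=O | intermediate
10 | (2S)-5,7-diacetoxy-2-[3-acetoxy-4-(3-methylbut-2-enyloxy)phenyl]chroman-4-one | CC(C)=CCOc1ccc([C@@H]2CC(=O)c3c(OC(C)=O)cc(OC(C)=O)cc3O2)cc1OC(C)=O | intermediate
11 | monotesone A | CC(C)=CCOc1ccc([C@@H]2CC(=O)c3c(O)cc(O)cc3O2)cc1O | target

**Step count**

Total: 7 steps. Longest linear sequence: 6 steps (3 → 5 → 7 → 8 → 9 → 10 → 11, steps 2 to 7).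

**Steps most likely to fail**

Risk 1, step 5. What may go wrong:
- low reactivity or poor facial selectivity of the aldehyde inside the chiral pocket;
- cationic oligomerisation of the styrene;
- acid-induced loss of the prenyl group;
- acid-induced shift of the 5-acetyl group to the C4 hydroxyl.

The fallback uses known chemistry (chalcone route and kinetic resolution by asymmetric transfer hydrogenation). It sets out from 5 and comes back at 10. Aldehyde 5 is treated with 3,4-dihydro-2H-pyran and PPTS to give 4-(3-methylbut-2-enyloxy)-3-(tetrahydropyran-2-yloxy)benzaldehyde F1. Commercial 2',4',6'-trihydroxyacetophenone is treated in the same way to give 1-[2-hydroxy-4,6-bis(tetrahydropyran-2-yloxy)phenyl]ethanone F2. Claisen–Schmidt condensation (KOH, EtOH) should give the tris-acetal 2'-hydroxychalcone F3. NaOAc in refluxing EtOH closes it by oxa-Michael addition to the racemic tris-acetal flavanone F4. PPTS in MeOH removes the three acetals to give racemic monotesone A F5, and Ac2O/pyridine gives the racemic triacetate F6. Kinetic resolution by transfer hydrogenation ([Cp*RhCl2]2 with TsDPEN of the appropriate hand, HCO2H/Et3N, EtOAc, stopped near half conversion) should reduce the 2R enantiomer to the cis-(2R,4R)-flavan-4-ol triacetate F7 and leave (S)-10, which re-enters the route at step 7.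

Risk 2, step 7. What may go wrong: partial racemisation at C2 by ring opening to the chalcone once the phenols are free, or incomplete cleavage of the hindered 5-acetate. The fallback exchanges the acetates for silyl ethers before the ketone exists. It sets out from 9 and comes back at 11. Compound 9 is deacetylated with K2CO3 in MeOH at 0 °C; without a carbonyl group there is no ring-opening pathway. After neutralisation this gives (2S,4S)-2-[3-hydroxy-4-(3-methylbut-2-enyloxy)phenyl]chroman-4,5,7-triol F8, used crude. TBSCl/imidazole in DMF at 0 °C should silylate the three phenols in preference to the hindered secondary alcohol, giving the tris-silyl flavan-4-ol F9. Dess–Martin oxidation gives the tris-silyl flavanone F10, and Et3N·3HF in THF (buffered fluoride) removes the silyl groups to give 11.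

Risk 3, step 3. What may go wrong: sluggish olefination of the phenolate and polymerisation of the electron-rich vinylphenol on concentration. The fallback avoids the free vinylphenol. It sets out from 5 and comes back at 8. TBSCl/imidazole gives 3-(tert-butyldimethylsilyloxy)-4-(3-methylbut-2-enyloxy)benzaldehyde F11. Wittig methylenation with one equivalent of ylide gives tert-butyldimethyl[2-(3-methylbut-2-enyloxy)-5-vinylphenoxy]silane F12. TBAF in THF at 0 °C liberates tetrabutylammonium 2-(3-methylbut-2-enyloxy)-5-vinylphenolate F13, which is acetylated in the same flask with Ac2O to give 8.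

**Further compounds**

F1 | step 5 | 4-(3-methylbut-2-enyloxy)-3-(tetrahydropyran-2-yloxy)benzaldehyde | O=Cc1ccc(OCC=C(C)C)c(OC2CCCCO2)c1
F2 | step 5 | 1-[2-hydroxy-4,6-bis(tetrahydropyran-2-yloxy)phenyl]ethanone | CC(=O)c1c(O)cc(OC2CCCCO2)cc1OC1CCCCO1
F3 | step 5 | (E)-1-[2-hydroxy-4,6-bis(tetrahydropyran-2-yloxy)phenyl]-3-[4-(3-methylbut-2-enyloxy)-3-(tetrahydropyran-2-yloxy)phenyl]prop-2-en-1-one | CC(C)=CCOc1ccc(/C=C/C(=O)c2c(O)cc(OC3CCCCO3)cc2OC2CCCCO2)cc1OC1CCCCO1
F4 | step 5 | racemic 5,7-bis(tetrahydropyran-2-yloxy)-2-[4-(3-methylbut-2-enyloxy)-3-(tetrahydropyran-2-yloxy)phenyl]chroman-4-one | CC(C)=CCOc1ccc(C2CC(=O)c3c(OC4CCCCO4)cc(OC4CCCCO4)cc3O2)cc1OC1CCCCO1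
F5 | step 5 | racemic monotesone A | CC(C)=CCOc1ccc(C2CC(=O)c3c(O)cc(O)cc3O2)cc1O
F6 | step 5 | racemic 5,7-diacetoxy-2-[3-acetoxy-4-(3-methylbut-2-enyloxy)phenyl]chroman-4-one | CC(C)=CCOc1ccc(C2CC(=O)c3c(OC(C)=O)cc(OC(C)=O)cc3O2)cc1OC(C)=O
F7 | step 5 | (2R,4R)-5,7-diacetoxy-2-[3-acetoxy-4-(3-methylbut-2-enyloxy)phenyl]chroman-4-ol | CC(C)=CCOc1ccc([C@H]2C[C@@H](O)c3c(OC(C)=O)cc(OC(C)=O)cc3O2)cc1OC(C)=O
F8 | step 7 | (2S,4S)-2-[3-hydroxy-4-(3-methylbut-2-enyloxy)phenyl]chroman-4,5,7-triol | CC(C)=CCOc1ccc([C@@H]2C[C@H](O)c3c(O)cc(O)cc3O2)cc1O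
F9 | step 7 | (2S,4S)-5,7-bis(tert-butyldimethylsilyloxy)-2-[3-(tert-butyldimethylsilyloxy)-4-(3-methylbut-2-enyloxy)phenyl]chroman-4-ol | CC(C)=CCOc1ccc([C@@H]2C[C@H](O)c3c(O[Si](C)(C)C(C)(C)C)cc(O[Si](C)(C)C(C)(C)C)cc3O2)cc1O[Si](C)(C)C(C)(C)C
F10 | step 7 | (2S)-5,7-bis(tert-butyldimethylsilyloxy)-2-[3-(tert-butyldimethylsilyloxy)-4-(3-methylbut-2-enyloxy)phenyl]chroman-4-one | CC(C)=CCOc1ccc([C@@H]2CC(=O)c3c(O[Si](C)(C)C(C)(C)C)cc(O[Si](C)(C)C(C)(C)C)cc3O2)cc1O[Si](C)(C)C(C)(C)C
F11 | step 3 | 3-(tert-butyldimethylsilyloxy)-4-(3-methylbut-2-enyloxy)benzaldehyde | O=Cc1ccc(OCC=C(C)C)c(O[Si](C)(C)C(C)(C)C)c1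
F12 | step 3 | tert-butyldimethyl[2-(3-methylbut-2-enyloxy)-5-vinylphenoxy]silane | C=Cc1ccc(OCC=C(C)C)c(O[Si](C)(C)C(C)(C)C)c1
F13 | step 3 | tetrabutylammonium 2-(3-methylbut-2-enyloxy)-5-vinylphenolate | C=Cc1ccc(OCC=C(C)C)c([O-])c1.CCCC[N+](CCCC)(CCCC)CCCC
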